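**Retrosynthetic overview**
1. 8 ⇐ 7 ⇐ 6: the one strategic disconnection is the benzylic ring-ether bond O1–C2, made by reductive cycloetherification of a γ-hydroxy aryl ketone. This is the new, enantioselective step; it sets C2 and C3, and C4 follows by epimerisation.
2. 6 (bis-lactol, racemic and stereolabile) ⇐ tetraol 4 by selective benzylic oxidation.
3. 4 ⇐ diketo diester 3 by global reduction; 3 ⇐ two molecules of β-keto ester 1 by oxidative enolate dimerisation (the C3–C4 bond).
4. Ring order: rings A and B of 6 close together as hemiketals in step 3. In step 4 ring B becomes the tetrahydrofuran of 8 and ring A is reopened to the aryl ketone and the CH2OH group.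

Ring numbering of 8 used below: O1, C2 (aryl, S), C3 (CH2OH, S), C4 (aroyl, R), C5 (CH2). Aryl and CH2OH are cis; CH2OH and aroyl are trans.

Acid A (step 4): IDPi, the imidodiphosphorimidate (BINOL-O2)P(=N–SO2CF3)–N=P(O2-BINOL)–NH–SO2CF3 built from two 3,3'-bis[3,5-bis(trifluoromethyl)phenyl]-1,1'-bi-2-naphthol units of the same configuration.

The facial sense of the new step cannot be predicted with certainty; it is to be established in a test run.

**Step 1**
Reactants: 1 ethyl 3-oxo-3-(3,4,5-trimethoxyphenyl)propanoate (two molecules)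
Product: 3 diethyl 2,3-bis(3,4,5-trimethoxybenzoyl)butanedioate, via α-iodo keto ester 2 (not isolated)
Conditions: NaH (1.05 equiv), THF, 0 °C; I2 (0.5 equiv), −78 °C to rt
Reagents that add atoms: iodine, [I][I] (adds I to intermediate 2 only; no atom of it remains in 3)
Why: Oxidative homocoupling of a β-keto ester enolate: half of the sodium enolate is iodinated to 2 and the other half displaces iodide (SN2); the two new centres are enolisable (rac/meso mixture) and need no control.

**Step 2**
Reactants: 3 diethyl 2,3-bis(3,4,5-trimethoxybenzoyl)butanedioate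
Product: 4 2,3-bis[hydroxy(3,4,5-trimethoxyphenyl)methyl]butane-1,4-diol
Conditions: LiBH4 (6 equiv), THF/MeOH 10:1, 0 to 50 °C; aq. NH4Cl work-up (kept neutral)
Reagents that add atoms: none
Why: Exhaustive borohydride reduction of both aryl ketones and both esters (LiBH4 is less basic than LiAlH4, which limits enolisation of the β-keto ester); the diastereomer mixture is accepted because step 3 erases the carbinol centres and step 4 re-equilibrates the backbone centres.

**Step 3**
Reactants: 4 2,3-bis[hydroxy(3,4,5-trimethoxyphenyl)methyl]butane-1,4-diol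
Product: 6 racemic cis-fused 1,4-bis(3,4,5-trimethoxyphenyl)tetrahydro-1H,3H-furo[3,4-c]furan-1,4-diol (bis-lactol), via open diketo diol 5 (not isolated)
Conditions: activated MnO2 (20 equiv), CH2Cl2, rt; filtration through Celite
Reagents that add atoms: none
Why: Chemoselective MnO2 oxidation of the two benzylic carbinols only; each new aryl ketone is trapped by the 1,4-related CH2OH as a five-membered hemiketal, which has no carbinol hydrogen and cannot be over-oxidised, giving the cis-fused bis-lactol as a racemate.

**Step 4**
Reactants: 6 racemic cis-fused bis-lactol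
Product: 8 [(3R,4S,5S)-4-(hydroxymethyl)-5-(3,4,5-trimethoxyphenyl)oxolan-3-yl](3,4,5-trimethoxyphenyl)methanone, via cis-fused lactol 7 (not isolated)
Conditions: acid A (5 mol%, whichever enantiomer leads to 8), Hantzsch ester (diethyl 2,6-dimethyl-1,4-dihydropyridine-3,5-dicarboxylate, 1.05 equiv), 5 Å MS, toluene, −20 °C; then DBU (0.3 equiv), rt
Reagents that add atoms: none
Why: Proposed new method: enantioselective reductive cycloetherification with dynamic kinetic resolution. Acid A ionises one hemiketal C–OH of 6 (water goes to the sieves) to a 2-aryl oxocarbenium ion held in the chiral IDPi anion pocket. This ion equilibrates with its cyclic enol ether and, through the ring-opened diketone 5, with all C3/C4 stereoisomers faster than it is reduced, so the racemic, stereolabile pool drains through the one ion pair that the chiral anion allows the Hantzsch ester to reduce. Hydride arrives on the convex face of the cis-fused bicycle (anti to the C3 substituent), which places the C2 aryl cis to CH2OH; this sets C2 (S) and C3 (S) together and locks the former ketone/alcohol pair as the ring ether C2–O1. DBU then opens the remaining lactol ring of 7 and epimerises C4 to the trans aryl ketone (4R), expected to be the more stable isomer, which cannot re-close and is inert to further reduction. The closest known reaction types are the chiral-phosphoric-acid/Hantzsch ester reductive amination of α-branched carbonyl compounds with dynamic kinetic resolution, chiral-anion-controlled hydride transfer to benzopyrylium ions, IDPi-controlled additions to cyclic aliphatic oxocarbenium ions, and the BF3·OEt2/Et3SiH reduction of aryl lactols (same convex-face diastereoselectivity).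

**Compound list**
1 | ethyl 3-oxo-3-(3,4,5-trimethoxyphenyl)propanoate | CCOC(=O)CC(=O)c1cc(OC)c(OC)c(OC)c1 | starting material
2 | ethyl 2-iodo-3-oxo-3-(3,4,5-trimethoxyphenyl)propanoate (racemic, not isolated) | CCOC(=O)C(I)C(=O)c1cc(OC)c(OC)c(OC)c1 | intermediate
3 | diethyl 2,3-bis(3,4,5-trimethoxybenzoyl)butanedioate (rac/meso mixture, centres enolisable) | CCOC(=O)C(C(=O)c1cc(OC)c(OC)c(OC)c1)C(C(=O)c1cc(OC)c(OC)c(OC)c1)C(=O)OCC | intermediate
4 | 2,3-bis[hydroxy(3,4,5-trimethoxyphenyl)methyl]butane-1,4-diol (diastereomer mixture) | OCC(C(O)c1cc(OC)c(OC)c(OC)c1)C(CO)C(O)c1cc(OC)c(OC)c(OC)c1 | intermediate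
5 | 2,3-bis(hydroxymethyl)-1,4-bis(3,4,5-trimethoxyphenyl)butane-1,4-dione (open form, stereoisomer mixture, not isolated) | OCC(C(=O)c1cc(OC)c(OC)c(OC)c1)C(CO)C(=O)c1cc(OC)c(OC)c(OC)c1 | intermediate
6 | cis-fused 1,4-bis(3,4,5-trimethoxyphenyl)tetrahydro-1H,3H-furo[3,4-c]furan-1,4-diol (bis-lactol; racemic, one enantiomer drawn, hemiketal carbons unassigned) | OC1(c3cc(OC)c(OC)c(OC)c3)[C@@H]2COC(O)(c4cc(OC)c(OC)c(OC)c4)[C@@H]2CO1 | intermediate
7 | cis-fused lactol: the ring-closed hemiketal of the C4 epimer of 8 (1,4-bis(3,4,5-trimethoxyphenyl)tetrahydro-1H,3H-furo[3,4-c]furan-1-ol, 4-aryl on the concave face, anomeric mixture, not isolated) | OC1(c3cc(OC)c(OC)c(OC)c3)[C@@H]2CO[C@H](c4cc(OC)c(OC)c(OC)c4)[C@@H]2CO1 | intermediate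
8 | [(3R,4S,5S)-4-(hydroxymethyl)-5-(3,4,5-trimethoxyphenyl)oxolan-3-yl](3,4,5-trimethoxyphenyl)methanone | COc1cc(C(=O)[C@H]2CO[C@H](c3cc(OC)c(OC)c(OC)c3)[C@@H]2CO)cc(OC)c1OC | target

**Totals**
Total step count: 4. Longest linear sequence: 4 steps.

**Steps most likely to fail**

Step 4 (the proposed new step). The risks are low enantioselectivity if the stereoisomers interconvert too slowly, a second reduction of 7 to the diaryl furofuran before C4 epimerises, and loss of acid strength to the pyridine by-product. The fallback uses known chemistry and sets out from 6. Et3SiH (1.0 equiv) and BF3·OEt2 in CH2Cl2 at −78 °C reduce one lactol with the same substrate-controlled convex-face hydride delivery and give the racemic cis-fused lactol F1. DBU in the same flask gives the racemate of 8 F2. Esterification of its primary alcohol with (S)-O-acetylmandelic acid (DCC, DMAP, CH2Cl2) gives the (S)-O-acetylmandelate of 8 F3 and the (S)-O-acetylmandelate of the mirror image of 8 F4, which are separated by chromatography or crystallisation. K2CO3 in MeOH at 0 °C cleaves F3, and the fallback comes back to the route at 8.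

Step 3. MnO2 may stall at the mono-ketone stage or lose the polar tetraol by adsorption. The fallback sets out from 4 and enforces the chemoselectivity with protecting groups. TBSCl (2.1 equiv) and imidazole in DMF at 0 °C silylate only the two primary alcohols to give the bis-silyl ether of 4 F5. Dess–Martin periodinane with NaHCO3 in CH2Cl2 oxidises both benzylic carbinols to the bis-silyl diketone F6. HF·pyridine in THF at 0 °C removes both silyl groups, the diol 5 closes, and the fallback comes back to the route at 6.

Step 2. The β-keto ester may enolise or fragment under hydride, or the esters may be reduced incompletely. The fallback sets out from 3 and reduces in two stages through an isolable lactone. NaBH4 in EtOH at 0 °C reduces only the ketones, and the γ-hydroxy esters lactonise to the dilactone F7. LiAlH4 in THF (0 °C to rt) then reduces both lactones, and the fallback comes back to the route at 4.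

**Further compounds**
F1 | step 4 | racemic cis-fused lactol (7 together with its mirror image) | OC1(c3cc(OC)c(OC)c(OC)c3)[C@@H]2CO[C@H](c4cc(OC)c(OC)c(OC)c4)[C@@H]2CO1.OC1(c3cc(OC)c(OC)c(OC)c3)[C@H]2CO[C@@H](c4cc(OC)c(OC)c(OC)c4)[C@H]2CO1
F2 | step 4 | racemate of 8 (8 together with its mirror image) | COc1cc(C(=O)[C@H]2CO[C@H](c3cc(OC)c(OC)c(OC)c3)[C@@H]2CO)cc(OC)c1OC.COc1cc(C(=O)[C@@H]2CO[C@@H](c3cc(OC)c(OC)c(OC)c3)[C@H]2CO)cc(OC)c1OC
F3 | step 4 | (S)-O-acetylmandelate of 8 | COc1cc(C(=O)[C@H]2CO[C@H](c3cc(OC)c(OC)c(OC)c3)[C@@H]2COC(=O)[C@@H](OC(C)=O)c4ccccc4)cc(OC)c1OC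
F4 | step 4 | (S)-O-acetylmandelate of the mirror image of 8 | COc1cc(C(=O)[C@@H]2CO[C@@H](c3cc(OC)c(OC)c(OC)c3)[C@H]2COC(=O)[C@@H](OC(C)=O)c4ccccc4)cc(OC)c1OC
F5 | step 3 | 1,4-bis-O-(tert-butyldimethylsilyl) ether of tetraol 4 (diastereomer mixture) | CC(C)(C)[Si](C)(C)OCC(C(O)c1cc(OC)c(OC)c(OC)c1)C(CO[Si](C)(C)C(C)(C)C)C(O)c1cc(OC)c(OC)c(OC)c1
F6 | step 3 | 2,3-bis[(tert-butyldimethylsilyloxy)methyl]-1,4-bis(3,4,5-trimethoxyphenyl)butane-1,4-dione (stereoisomer mixture) | CC(C)(C)[Si](C)(C)OCC(C(=O)c1cc(OC)c(OC)c(OC)c1)C(CO[Si](C)(C)C(C)(C)C)C(=O)c1cc(OC)c(OC)c(OC)c1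
F7 | step 2 | 3,6-bis(3,4,5-trimethoxyphenyl)tetrahydro-1H,4H-furo[3,4-c]furan-1,4-dione (dilactone, stereoisomer mixture) | O=C1OC(c3cc(OC)c(OC)c(OC)c3)C2C1C(c4cc(OC)c(OC)c(OC)c4)OC2=O
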